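Which way of charging leaves the highest share of target at work-up: the dosed flask, the flow tank or the closed flask?

- the set-up with the highest share of target in all that became target or over-reaction product, at the outlet or at the end ("none" if the first two lie within 2 percentage points) (midnight / autumn / winter / none)
- share of target in all that became target or over-reaction product, at the outlet or at the end, midnight
- share of target in all that became target or over-reaction product, at the outlet or at the end, autumn
- share of target in all that became target or over-reaction product, at the outlet or at the end, winter

common to all: precatalyst 0.35 mM

| run | substrate | time | remark |
|---|---|---|---|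
| midnight | 0.35 M (fed, over 12.0 h) | 15 h | a stirred flask in which substrate is dosed at a steady rate over 12.0 h without added volume, worked up at 15 h |
| autumn | 0.35 M |  | one stirred flow tank at steady state, fed with the mixture as stated, mean residence time 15 h |
| winter | 0.35 M | 15 h | everything together in a closed stirred flask, run for 15 h |

    target → over-reaction product (k1 = 0.146 h⁻¹)
    substrate + free catalyst → catalyst intermediate A (k2 = 7500 M⁻¹ h⁻¹)
    catalyst intermediate A ⇌ catalyst intermediate B (K3 = 36.4, k3 = 6260 h⁻¹)
    catalyst intermediate B → free catalyst + target (k4 = 478 h⁻¹)
    precatalyst → free catalyst (k5 = 0.0793 h⁻¹)

- the stated concentrations are those of everything mixed, before any reaction; amounts are the same in each set-up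
- the feed brings no volume worth counting
- run time (midnight): 15 h

Target, once made, goes first-order to over-reaction product, so I work in powers of ten and take its decade time, the hours that cost it one power of ten, 15.8 h; a portion of target made at one moment then falls one power for each decade time of age, age being the hours from making to work-up. Before any reckoning I ask what each given number can move.

| Given | Enters as | If it is off |
|---|---|---|
| 0.146 h⁻¹ | decade time | every logarithm moves in proportion |
| 0.0793 h⁻¹, 0.35 mM | arrival of catalyst | age moves in midnight |
| 6260 h⁻¹, 36.4, 478 h⁻¹ | turnover 433 h⁻¹ | step 4 is slower than step 3, and the turnover is nearly all of 478 h⁻¹ |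
| 7500 M⁻¹ h⁻¹ | [substrate] of 0.0577 M at half the ceiling | age moves through the lag |

In autumn the tank balance makes over-reaction product over target equal to 2.19, so conversion cancels and the share is 31.3 %.

In midnight the full catalyst ceiling of 0.152 M h⁻¹ is higher than the feed of 0.0292 M h⁻¹, but precatalyst has a half-life of 8.74 h. Target cannot run ahead of the feed, so its middle age is at most 9.00 h, which is 0.570 of a power and a rough floor of 27.0 %. My reckoning stops there; I carry no number for the lag or for winter.

The forecast names midnight, with 39.5 % for midnight, 31.3 % for autumn and 30.5 % for winter, holding that “consumption lags the feed early”.

The flask gives midnight, at 39.5 % against 31.3 % in autumn and 30.5 % in winter. In midnight, half of the turnover of step 4 up to work-up is done by 8.14 h, an age of 6.86 h, which in decade times reads as 36.8 %. Left standing to 2.5 d, the same flask has 2.86 more powers to lose, which takes 39.5 % to 0.0554 %, and the reading there is 0.0555 %.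

(Its constants are assumed; the result is computed.)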